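# Proposed synthesis of (2S,3E)-1-(7-formylcyclopenta[c]pyran-4-yl)-4,8-dimethylnona-3,7-dien-2-yl acetate (19)

## The problem

The target 19 is (2S,3E)-1-(7-formylcyclopenta[c]pyran-4-yl)-4,8-dimethylnona-3,7-dien-2-yl acetate. Its nucleus is a pseudoazulene: pyran ring A (C1, O2, C3, C4, C4a, C7a) is fused along C4a–C7a to the five-membered ring B (C4a, C5, C6, C7, C7a), with a formyl group on C7 and the side chain on C4. The bicycle is a 10π push–pull system in which O2 feeds electron density into ring B and on to the aldehyde, so electrophiles go to C5 and C7 and nucleophiles to C1 and C3; C4 cannot be addressed selectively on the finished nucleus, and its handle has to be built in with the ring. The side chain carries the only stereocentre, C2' (S), a secondary allylic carbinol carbon between C1'H2 and the (E)-C3'=C4' double bond; with no second stereocentre there is nothing to relay it, so it must come from a reagent or catalyst, and the E geometry is a separate task. Several groups need mild handling: the allylic acetate (ionisation, elimination to a triene), the formylpseudoazulene (ring B protonates in strong acid, hard nucleophiles open ring A at C1 or C3, peroxides can attack the electron-rich ring and the formyl group) and the two trisubstituted alkenes. The acetate should therefore go on last, and only a few gentle steps should follow the union of nucleus and chain. The enabling feature is the array C4(sp2)–C1'H2–C2'H(O)–C3'(sp2): an sp2 carbon, a methylene, and a heteroatom-bearing methine that carries a second sp2 carbon. This is the pattern left when a vinyl group on boron is inserted between an sp2 electrophile and an alkenyl group that migrates from boron to carbon, with boron standing in for the oxygen at C2'.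

## Retrosynthesis

**19 to 17 (C–O bonds at C2').** The acetyl–oxygen bond is cut first, giving the (S)-alcohol 18, and the C2'–O bond is then traced back to a C2'–B bond in the allylic pinacol boronic ester 17. Placing oxygen after the skeleton is complete avoids any organometallic with a leaving group in the β-position and keeps the ionisable allylic acetate out of all C–C bond-forming steps. The forward reactions must oxidise C–B with retention and acylate under non-ionising conditions, in the presence of the C7 aldehyde.

**17 to 8 and 16 (C4–C1' and C2'–C3').** Both bonds that flank the C1'–C2' unit are cut at once. This leads to the heteroaryl bromide 8, vinylboronic ester 14 and the alkenyllithium 15, the last two combined as the borate 16. The neighbouring cuts are weaker: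
- An sp2–sp3 coupling at C4–C1' alone needs a β-oxygenated alkylmetal, which eliminates.
- Metalation of C4 for an epoxide opening is not compatible with the aldehyde.
- Addition of the alkenyl group to an arylacetaldehyde forms only one of the two bonds and needs the two-carbon link built first.

The chosen cut reduces a chiral 20-carbon intermediate to three achiral pieces and lets one catalyst set C2'. The forward reaction must activate the vinyl group and not the trisubstituted alkenyl group, avoid direct alkenyl transfer, and leave the aldehyde alone.

**15 to 9 (the E-alkenyl fragment).** The C–Li bond is traced to the C–I bond of iodide 13. The C2–CH3 and C1–I bonds of 13 are cut to the terminal alkyne 11, and 11 comes from the methyl ketone 9 by loss of the carbonyl oxygen. Syn methylmetalation of an alkyne fixes the E geometry by mechanism. An olefination of a ketone would give a mixture of geometric isomers, so this cut is preferred. Fragment 9 is an inexpensive C8 ketone.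

**8 to 6 (ring B: C6=C7, then aromatisation).** The pseudoazulene 8 is taken back to the pyranol 7, which needs only loss of water and unmasking of the aldehyde. Ring B of 7 is opened at C6=C7 to the diene 6. A single-step alternative would be an intramolecular vinylogous aldol condensation of a butenal side chain onto the pyranone carbonyl. It would be shorter, but that carbonyl has no record as an aldol acceptor for simple enolisable partners, and the basic conditions threaten ring A. The metathesis route uses only reaction types with broad precedent, and the driving force of the final aromatisation is large. The forward steps must close a cyclopentene with a trisubstituted double bond and then dehydrate without strong acid.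

**6 to 1 and 2 (C4a–C5 and C7–C7a).** The allyl group of 6 is removed at C4a–C5, giving the pyranone 5. The alkenyl group of 5 is removed at C7–C7a, giving the acrolein acetal bromide 1 and the symmetric dibromopyranone 2. The two bromines of 2 are equivalent: whichever couples, the other ends as the C4 bromine of 8. This answers the problem that C4 cannot be halogenated on the finished nucleus. The forward steps need mono-coupling of a dibromide and 1,2-addition of an allyl nucleophile to a cross-conjugated carbonyl.

## Roads not taken

**Alternative 1:** Ring A is cut at O2–C3 and C4–C4a. The forward key step is an inverse-demand hetero-Diels–Alder reaction between 2-formylcyclopent-2-en-1-one A1, acting as a 1-oxadiene, and the chiral enol ether (2S)-2-[(1E)-2,6-dimethylhepta-1,5-dien-1-yl]-2,3-dihydrofuran A2. It gives the tricyclic furo[2,3-b]pyran acetal A3.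
- Merits: the step is convergent and needs no metal or halide. It forms ring A, the C4–C1' bond and the C2' oxygen function in one thermal step. In this respect it is better than the chosen plan, which needs a statistical mono-coupling and a chiral palladium catalyst.
- Weak points: A3 is far from the target. Three new sp3 centres (C3, C4, C4a) are made only to be flattened, and two dehydrogenations are required. The furanoside acetal has to be opened selectively to free C2'–OH and the C3=C4 double bond. C7 carries a ketone, not the formyl carbon, so a one-carbon homologation on a sensitive intermediate is still needed. C2' must already be present in A2, which needs its own asymmetric synthesis, and A1 polymerises easily.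
- Comparison: the chosen plan builds the aromatic nucleus from flat, achiral material at the correct oxidation level, and only two steps follow the fragment union.

**Alternative 2:** Ring B is traced to a benzo ring, with the C7–C7a bond formed by ring contraction. The forward key step is photolysis of the quinone diazide 4-[(2S,3E)-2-(tert-butyldimethylsilyloxy)-4,8-dimethylnona-3,7-dien-1-yl]-7-diazo-1H-isochromene-1,8(7H)-dione A4. Wolff rearrangement and trapping of the ketene with MeNHOMe give the amide A5.
- Merits: benzenoid chemistry places every substituent with certainty, and the ring contraction of ortho-quinone diazides is a dependable photoreaction. It delivers the C7 carbon regiospecifically. In regiochemical security and robustness of early intermediates this road is at least as good as the chosen one.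
- Weak points: A5 is a lactone at C1 and a 5H-dihydro compound. C1 must be reduced from carbonyl to enol-ether CH and the amide to the aldehyde, two hydride-level adjustments that must be told apart on a base-sensitive system. The diene side chain is exposed to ultraviolet light. A4 needs an aminohydroxyisocoumarin that already carries the whole chiral chain, so the stereocentre travels through a long linear sequence including diazotisation.
- Comparison: the chosen plan has the formyl group at its final oxidation state from compound 8 onward, and sets C2' late in the step that attaches the chain.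

**Alternative 3:** Ring A is cut at C3=C4. The forward key step is a reductive ketone–formate coupling with low-valent titanium (TiCl3/Zn) on the fulvene (Z)-{2-[(3S,4E)-3-(tert-butyldimethylsilyloxy)-5,9-dimethyldeca-4,8-dienoyl]cyclopenta-2,4-dien-1-ylidene}methyl formate A6. It gives the pyran A7 directly.
- Merits: the aromatic bicycle forms in one step with the chain in place, with no halogen, no palladium and no later oxidation-state change in ring A. On paper it is the shortest way to the ring system.
- Weak points: the β-silyloxy ketone is exposed to a strong reductant, and the ketyl or titanium enolate can expel the C2' oxygen. The formate of an acidic hydroxyfulvene is an active ester and can transfer its formyl group. A7 lacks the C7 aldehyde and is an acceptor-free, air-sensitive pseudoazulene. A late formylation must choose C7 over C5 with little to bias it. C2' must again be made earlier by a separate asymmetric step.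
- Comparison: the chosen plan keeps the stabilising aldehyde on the nucleus throughout and fixes the substitution pattern through the symmetry of 2.

Key step: step 7

Assumption: compounds 1, 2, 9 and 14 are taken as purchasable, and the MandyPhos antipode is chosen by the known facial model for alkenyl migration so that C2' forms as (S), to be confirmed on alcohol 18 by Mosher ester analysis.

## Route

Step 1
Reactants: 1 2-bromo-3,3-diethoxyprop-1-ene; 2 3,5-dibromo-4H-pyran-4-one
Product: 5 3-bromo-5-(3,3-diethoxyprop-1-en-2-yl)-4H-pyran-4-one, via alkenyllithium 3 (not isolated), via alkenylzinc chloride 4 (not isolated)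
Conditions: 1, t-BuLi (2 equiv), Et2O, −78 °C; ZnCl2, THF, −78 °C → rt; 2 (3 equiv), Pd(PPh3)4 (5 mol%), THF, rt → 45 °C
Reagents that add atoms: none
Why: Negishi cross-coupling: bromine–lithium exchange and transmetalation to zinc give an alkenylzinc chloride that couples with the activated C(sp2)–Br bond of the α-bromo vinylogous ester under zerovalent palladium. The two bromines of 2 are equivalent, so the only selectivity needed is mono- over double coupling, which the excess of recoverable 2 should secure; the surviving bromine becomes the C4 handle.

Step 2
Reactants: 5 3-bromo-5-(3,3-diethoxyprop-1-en-2-yl)-4H-pyran-4-one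
Product: 6 rac-3-bromo-5-(3,3-diethoxyprop-1-en-2-yl)-4-(prop-2-en-1-yl)-4H-pyran-4-ol
Conditions: allylMgBr (1.2 equiv), THF, −78 °C; aq. NaHCO3 work-up
Reagents that add atoms: allylmagnesium bromide, C=CC[Mg]Br
Why: Grignard 1,2-addition: allylmagnesium halides add to hindered, cross-conjugated ketones through a six-membered transition state in preference to conjugate addition, and carbonyl addition of organomagnesium reagents to 4-pyranones is the classical entry to 4-substituted pyranols and pyrylium salts. The new carbinol centre forms racemic and is erased in step 4.

Step 3
Reactants: 6 rac-3-bromo-5-(3,3-diethoxyprop-1-en-2-yl)-4-(prop-2-en-1-yl)-4H-pyran-4-ol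
Product: 7 rac-4-bromo-7-(diethoxymethyl)cyclopenta[c]pyran-4a(5H)-ol
Conditions: second-generation Grubbs catalyst (5 mol%), CH2Cl2, 40 °C
Reagents that add atoms: none
Why: Ring-closing olefin metathesis between the allyl group and the 1,1-disubstituted alkene forms C6=C7 and closes ring B as a cyclopentene. The ring enol-ether double bonds are trisubstituted and should stay out of the catalytic cycle, and the free tertiary alcohol is tolerated.

Step 4
Reactants: 7 rac-4-bromo-7-(diethoxymethyl)cyclopenta[c]pyran-4a(5H)-ol
Product: 8 4-bromocyclopenta[c]pyran-7-carbaldehyde
Conditions: PPTS (cat.), acetone/H2O, rt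
Reagents that add atoms: water, O
Why: Acid-catalysed dehydration with acetal hydrolysis: the tertiary 4-pyranol ionises to a ring-fused pyrylium ion, loss of a C5 proton gives the neutral 10π pseudoazulene, and the acetal on the now electron-rich C7 hydrolyses to the aldehyde. The push–pull stabilisation of 8 drives all three events.

Step 5
Reactants: 9 6-methylhept-5-en-2-one
Product: 11 6-methylhept-5-en-1-yne, via enol phosphate 10 (not isolated)
Conditions: LiN(i-Pr)2 (1.05 equiv), THF, −78 °C; ClP(O)(OEt)2, −78 °C → rt; LiN(i-Pr)2 (2.3 equiv), −78 °C → rt
Reagents that add atoms: none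
Why: Methyl ketone to terminal alkyne by the enol phosphate route: kinetic deprotonation at the methyl group, O-phosphorylation and base-induced β-elimination of diethyl phosphate. The excess amide holds the product as its acetylide until work-up, which suppresses allene formation.

Step 6
Reactants: 11 6-methylhept-5-en-1-yne
Product: 13 (1E)-1-iodo-2,6-dimethylhepta-1,5-diene, via alkenylalane 12 (not isolated)
Conditions: Me3Al (2 equiv), Cp2ZrCl2 (25 mol%), CH2Cl2, 0 °C → rt; I2, THF, −30 → 0 °C
Reagents that add atoms: trimethylaluminium, C[Al](C)C; iodine, II
Why: Negishi zirconium-catalysed carboalumination adds methyl and aluminium syn across the terminal alkyne with methyl on the internal carbon, and iodinolysis of the C–Al bond with retention gives the (E)-iodide. The remote trisubstituted alkene does not react.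

Step 7
Reactants: 13 (1E)-1-iodo-2,6-dimethylhepta-1,5-diene; 14 4,4,5,5-tetramethyl-2-vinyl-1,3,2-dioxaborolane; 8 4-bromocyclopenta[c]pyran-7-carbaldehyde
Product: 17 2-[(2S,3E)-1-(7-formylcyclopenta[c]pyran-4-yl)-4,8-dimethylnona-3,7-dien-2-yl]-4,4,5,5-tetramethyl-1,3,2-dioxaborolane, via alkenyllithium 15 (not isolated), via lithium bis(alkenyl)borate 16 (not isolated)
Conditions: 13, t-BuLi (2 equiv), Et2O, −78 °C; 14, −78 °C → rt; evaporate, THF; 8 (limiting), Pd(OAc)2 (3 mol%), MandyPhos (3.6 mol%), NaOTf (2 equiv), 60 °C
Reagents that add atoms: none
Why: The closest known reaction type is the palladium-catalysed enantioselective conjunctive cross-coupling of bis(alkenyl)borates with C(sp2) electrophiles, which gives α-chiral allylic boronic esters. Zerovalent palladium carrying the MandyPhos ligand inserts into the C4–Br bond of 8, the only carbon–halogen bond present, and NaOTf strips bromide and the iodide left from the exchange, so that a cationic arylpalladium species binds the vinyl group of 16 instead of taking the alkenyl group by direct transmetalation. π-Activation triggers a 1,2-metallate shift: the alkenyl group moves from boron to the boron-bearing carbon, forming C2'–C3' anti to palladium, palladium becomes bonded to C1', and reductive elimination then forms C4–C1'; no ring closes. C2' is the only new stereocentre and is set by the chiral bisphosphine, which selects the face of the bound vinyl group; nothing in the achiral partners biases it. The step needs the unsubstituted vinyl group to be the one activated, which the steric difference between it and the trisubstituted alkenyl group should secure, and the migrating sp2 carbon keeps its E geometry because its σ-bond, not its π-bond, is transferred. The wide-bite-angle ligand favours reductive elimination over β-hydride loss from the C1'–palladium intermediate. The C7 formyl group is the acceptor end of a vinylogous formate and the organolithium is fully consumed in forming 16 before 8 is added, so carbonyl addition is not expected to compete; 17 is taken on promptly to limit allylboration of that aldehyde.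

Step 8
Reactants: 17 2-[(2S,3E)-1-(7-formylcyclopenta[c]pyran-4-yl)-4,8-dimethylnona-3,7-dien-2-yl]-4,4,5,5-tetramethyl-1,3,2-dioxaborolane
Product: 18 4-[(2S,3E)-2-hydroxy-4,8-dimethylnona-3,7-dien-1-yl]cyclopenta[c]pyran-7-carbaldehyde
Conditions: NaBO3·4H2O (4 equiv), THF/H2O, 0 °C → rt
Reagents that add atoms: sodium perborate tetrahydrate (NaBO3·4H2O), [Na+].[Na+].O[B-]1(O)OO[B-](O)(O)OO1.O.O.O.O.O.O
Why: Oxidation of the secondary allylic boronic ester by perborate: hydroperoxide adds to boron and C2' migrates from boron to oxygen with retention, so (S)-17 should give (S)-18 without allylic transposition. The mildly basic, buffered oxidant is chosen to spare the vinylogous formyl group and ring A.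

Step 9
Reactants: 18 4-[(2S,3E)-2-hydroxy-4,8-dimethylnona-3,7-dien-1-yl]cyclopenta[c]pyran-7-carbaldehyde
Product: 19 (2S,3E)-1-(7-formylcyclopenta[c]pyran-4-yl)-4,8-dimethylnona-3,7-dien-2-yl acetate
Conditions: Ac2O, DMAP (cat.), pyridine, CH2Cl2, 0 °C → rt
Reagents that add atoms: acetic anhydride, CC(=O)OC(C)=O
Why: DMAP-catalysed acylation of the secondary allylic alcohol under basic conditions that neither ionise C2' nor touch the aldehyde. No bond to C2' is broken, so its configuration is kept.

## Compound list

1 | 2-bromo-3,3-diethoxyprop-1-ene (2-bromoacrolein diethyl acetal) | C=C(Br)C(OCC)OCC | starting material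
2 | 3,5-dibromo-4H-pyran-4-one | O=C1C(Br)=COC=C1Br | starting material
3 | (3,3-diethoxyprop-1-en-2-yl)lithium | [Li]C(=C)C(OCC)OCC | intermediate
4 | chloro(3,3-diethoxyprop-1-en-2-yl)zinc | Cl[Zn]C(=C)C(OCC)OCC | intermediate
5 | 3-bromo-5-(3,3-diethoxyprop-1-en-2-yl)-4H-pyran-4-one | O=C1C(Br)=COC=C1C(=C)C(OCC)OCC | intermediate
6 | rac-3-bromo-5-(3,3-diethoxyprop-1-en-2-yl)-4-(prop-2-en-1-yl)-4H-pyran-4-ol (racemic at the carbinol carbon) | OC1(CC=C)C(Br)=COC=C1C(=C)C(OCC)OCC | intermediate
7 | rac-4-bromo-7-(diethoxymethyl)cyclopenta[c]pyran-4a(5H)-ol (OH on C4a, CH2 at C5, double bonds C1=C7a, C3=C4, C6=C7; racemic at C4a) | OC12CC=C(C(OCC)OCC)C2=COC=C1Br | intermediate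
8 | 4-bromocyclopenta[c]pyran-7-carbaldehyde | Brc1cocc2c(C=O)ccc1-2 | intermediate
9 | 6-methylhept-5-en-2-one | CC(=O)CCC=C(C)C | starting material
10 | diethyl 6-methylhepta-1,5-dien-2-yl phosphate | C=C(CCC=C(C)C)OP(=O)(OCC)OCC | intermediate
11 | 6-methylhept-5-en-1-yne | C#CCCC=C(C)C | intermediate
12 | [(1E)-2,6-dimethylhepta-1,5-dien-1-yl]dimethylalane | C[Al](C)/C=C(\C)CCC=C(C)C | intermediate
13 | (1E)-1-iodo-2,6-dimethylhepta-1,5-diene | I/C=C(\C)CCC=C(C)C | intermediate
14 | 4,4,5,5-tetramethyl-2-vinyl-1,3,2-dioxaborolane (vinylboronic acid pinacol ester) | C=CB1OC(C)(C)C(C)(C)O1 | starting material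
15 | [(1E)-2,6-dimethylhepta-1,5-dien-1-yl]lithium | [Li]/C=C(\C)CCC=C(C)C | intermediate
16 | lithium [(1E)-2,6-dimethylhepta-1,5-dien-1-yl](ethenyl)(pinacolato)borate | [Li+].C=C[B-]1(/C=C(\C)CCC=C(C)C)OC(C)(C)C(C)(C)O1 | intermediate
17 | 2-[(2S,3E)-1-(7-formylcyclopenta[c]pyran-4-yl)-4,8-dimethylnona-3,7-dien-2-yl]-4,4,5,5-tetramethyl-1,3,2-dioxaborolane | CC1(C)OB(OC1(C)C)[C@H](/C=C(\C)CCC=C(C)C)Cc1cocc2c(C=O)ccc1-2 | intermediate
18 | 4-[(2S,3E)-2-hydroxy-4,8-dimethylnona-3,7-dien-1-yl]cyclopenta[c]pyran-7-carbaldehyde | O[C@H](/C=C(\C)CCC=C(C)C)Cc1cocc2c(C=O)ccc1-2 | intermediate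
19 | (2S,3E)-1-(7-formylcyclopenta[c]pyran-4-yl)-4,8-dimethylnona-3,7-dien-2-yl acetate | CC(=O)O[C@H](/C=C(\C)CCC=C(C)C)Cc1cocc2c(C=O)ccc1-2 | target

## Step count and least certain steps

Total step count: 9. Longest linear sequence: 7 steps (steps 1, 2, 3, 4, 7, 8, 9, from 1 and 2); the alkenyl fragment joins after 2 steps (5, 6).

**Step 7 (key step).** This bromide class has not been used in a conjunctive coupling. The most likely failure is loss of the formyl group to boron nucleophiles during the hours at 60 °C, either by addition of borate 16 or, more probably, by allylboration from the product 17 as it accumulates. A second channel is direct transfer of the alkenyl group to palladium if halide is not fully sequestered. The fallback keeps the same bond construction but masks the aldehyde; it sets out from 7 and returns at 19. Dehydration of 7 under basic conditions (MsCl, Et3N, CH2Cl2, 0 °C) should give 4-bromo-7-(diethoxymethyl)cyclopenta[c]pyran F1 with the acetal intact. Coupling of F1 with 16 under the conditions of step 7 should give 2-[(2S,3E)-1-[7-(diethoxymethyl)cyclopenta[c]pyran-4-yl]-4,8-dimethylnona-3,7-dien-2-yl]-4,4,5,5-tetramethyl-1,3,2-dioxaborolane F2. Oxidation with anhydrous Me3NO, chosen because the acceptor-free nucleus is more sensitive to peroxide, should give (2S,3E)-1-[7-(diethoxymethyl)cyclopenta[c]pyran-4-yl]-4,8-dimethylnona-3,7-dien-2-ol F3. Acetylation should give (2S,3E)-1-[7-(diethoxymethyl)cyclopenta[c]pyran-4-yl]-4,8-dimethylnona-3,7-dien-2-yl acetate F4, and PPTS in wet acetone should release the aldehyde to give 19. The acetal series must be handled under inert gas in base-washed glassware.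

**Step 2.** The most likely failure is conjugate attack of the Grignard reagent at C2 or C6 of the pyranone with opening of the ring, followed in likelihood by ionisation of the pyranol 6 during work-up or chromatography. The fallback closes ring B without any carbonyl addition of an organometallic; it sets out from 2 and returns at 8. Palladium-catalysed hydrostannation of 1,1-diethoxybut-2-yne (Bu3SnH, Pd(PPh3)2Cl2) should place tin next to the acetal carbon and give tributyl[(2E)-1,1-diethoxybut-2-en-2-yl]stannane F5. Stille coupling of F5 with excess 2 (Pd(PPh3)4, CuI, DMF) should give 3-bromo-5-[(2Z)-1,1-diethoxybut-2-en-2-yl]-4H-pyran-4-one F6, and dilute aqueous acid should give (2Z)-2-(5-bromo-4-oxo-4H-pyran-3-yl)but-2-enal F7. Treatment of F7 with DBU should form the dienolate, in which rotation about the former double bond lets the terminal carbon reach the pyranone carbonyl (5-exo attack at C=O, against 5-endo attack at the ring enone carbon). Vinylogous aldol condensation and loss of water would then give 8. This closure has no direct precedent on a pyranone carbonyl and is held in reserve for that reason.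

**Step 8.** The most likely failure is oxidative degradation of the nucleus: peroxide attack on the formyl group (Dakin-type cleavage) or on the electron-rich ring B competing with oxidation at boron. The fallback reaches 18 without any carbon–boron oxidation; it sets out from 8 and returns at 18. Stille coupling of 8 with tributyl[(Z)-2-ethoxyethenyl]stannane (Pd(PPh3)4, CuI) should give 4-[(Z)-2-ethoxyethenyl]cyclopenta[c]pyran-7-carbaldehyde F8, and mild acid hydrolysis should give (7-formylcyclopenta[c]pyran-4-yl)acetaldehyde F9. Alkenyllithium 15 would be transmetalated to zinc (ZnBr2) and added to F9 under a chiral amino-alcohol catalyst. The aliphatic aldehyde should react in preference to the deactivated C7 formyl group, and the ligand antipode would be chosen to give (S)-18. The price is lower expected enantioselectivity with an enolisable arylacetaldehyde.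

## Further compounds

F1 | step 7 | 4-bromo-7-(diethoxymethyl)cyclopenta[c]pyran | Brc1cocc2c(C(OCC)OCC)ccc1-2
F2 | step 7 | 2-[(2S,3E)-1-[7-(diethoxymethyl)cyclopenta[c]pyran-4-yl]-4,8-dimethylnona-3,7-dien-2-yl]-4,4,5,5-tetramethyl-1,3,2-dioxaborolane | CC1(C)OB(OC1(C)C)[C@H](/C=C(\C)CCC=C(C)C)Cc1cocc2c(C(OCC)OCC)ccc1-2
F3 | step 7 | (2S,3E)-1-[7-(diethoxymethyl)cyclopenta[c]pyran-4-yl]-4,8-dimethylnona-3,7-dien-2-ol | O[C@H](/C=C(\C)CCC=C(C)C)Cc1cocc2c(C(OCC)OCC)ccc1-2
F4 | step 7 | (2S,3E)-1-[7-(diethoxymethyl)cyclopenta[c]pyran-4-yl]-4,8-dimethylnona-3,7-dien-2-yl acetate | CC(=O)O[C@H](/C=C(\C)CCC=C(C)C)Cc1cocc2c(C(OCC)OCC)ccc1-2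
F5 | step 2 | tributyl[(2E)-1,1-diethoxybut-2-en-2-yl]stannane | C/C=C(/[Sn](CCCC)(CCCC)CCCC)C(OCC)OCC
F6 | step 2 | 3-bromo-5-[(2Z)-1,1-diethoxybut-2-en-2-yl]-4H-pyran-4-one | C/C=C(/C1=COC=C(Br)C1=O)C(OCC)OCC
F7 | step 2 | (2Z)-2-(5-bromo-4-oxo-4H-pyran-3-yl)but-2-enal | C/C=C(/C1=COC=C(Br)C1=O)C=O
F8 | step 8 | 4-[(Z)-2-ethoxyethenyl]cyclopenta[c]pyran-7-carbaldehyde | CCO/C=C\c1cocc2c(C=O)ccc1-2
F9 | step 8 | (7-formylcyclopenta[c]pyran-4-yl)acetaldehyde | O=CCc1cocc2c(C=O)ccc1-2
A1 | alternative 1 | 2-formylcyclopent-2-en-1-one | O=CC1=CCCC1=O
A2 | alternative 1 | (2S)-2-[(1E)-2,6-dimethylhepta-1,5-dien-1-yl]-2,3-dihydrofuran | C1=CO[C@H](/C=C(\C)CCC=C(C)C)C1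
A3 | alternative 1 | cyclopentanone-fused furo[2,3-b]pyran acetal (endo adduct, formed anti to the alkenyl group) | O=C1CC[C@H]2C1=CO[C@H]1O[C@H](/C=C(\C)CCC=C(C)C)C[C@@H]21
A4 | alternative 2 | 4-[(2S,3E)-2-(tert-butyldimethylsilyloxy)-4,8-dimethylnona-3,7-dien-1-yl]-7-diazo-1H-isochromene-1,8(7H)-dione | CC(C)(C)[Si](C)(C)O[C@H](/C=C(\C)CCC=C(C)C)CC1=COC(=O)C2=C1C=CC(=[N+]=[N-])C2=O
A5 | alternative 2 | N-methoxy-N-methyl-4-[(2S,3E)-2-(tert-butyldimethylsilyloxy)-4,8-dimethylnona-3,7-dienyl]-1-oxo-1,5-dihydrocyclopenta[c]pyran-7-carboxamide | CC(C)(C)[Si](C)(C)O[C@H](/C=C(\C)CCC=C(C)C)CC1=COC(=O)C2=C1CC=C2C(=O)N(C)OC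
A6 | alternative 3 | (Z)-{2-[(3S,4E)-3-(tert-butyldimethylsilyloxy)-5,9-dimethyldeca-4,8-dienoyl]cyclopenta-2,4-dien-1-ylidene}methyl formate | O=CO/C=C1/C=CC=C1C(=O)C[C@H](O[Si](C)(C)C(C)(C)C)/C=C(\C)CCC=C(C)C
A7 | alternative 3 | 4-[(2S,3E)-2-(tert-butyldimethylsilyloxy)-4,8-dimethylnona-3,7-dienyl]cyclopenta[c]pyran | CC(C)(C)[Si](C)(C)O[C@H](/C=C(\C)CCC=C(C)C)Cc1cocc2cccc1-2
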